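**Plan**

1. Numbering (lignan style): oxolane O–C7(aryl ring A)–C8(C9H2OH)–C8'(C7'H(OH)–aryl ring B)–C9'H2. Retrosynthetic cuts: ring O–C7 (made last), C7–C8 (enolate benzylation), C7'–C8' (aldol); the C9/C9' carbons go back to a succinate.
2. Forward: succinate half ester on an oxazolidinone → Evans syn aldol with silylated vanillin (ring B, C7', C8') → temporary γ-lactone between C9 and O9' → trans benzylation (ring A, C8) → lactone reduced to the 1,4-diol → oxolane ring closed last.
3. Enabling feature: the phenolic OH of ring A is para to C7, so C7–H of the free phenol can be oxidised to a p-quinone methide. The C9' hydroxyl is 1,4-related to C7 (O9'–C9'–C8'–C8–C7), so its addition closes the five-membered ring.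
4. Stereochemistry: C7' and C8' from (S)-4-benzyloxazolidinone (syn aldol); C8 by trans alkylation of the lactone (relay from C8'); C7 by substrate control in the ring closure (aryl trans to C9).
5. Helpers: silyl ethers on the ring B phenol and on O7' keep that half out of the oxidation; a benzyl ether on the ring A phenol is removed just before the key step; auxiliary and lactone are removed by hydride.

Key step: step 10

Remark: TBS = tert-butyldimethylsilyl; the target SMILES is read as (7S,8R,7'S,8'R) in the numbering above, and this isomer is the one built.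

**Route**

Step 1
Reactants: 1 vanillin (4-hydroxy-3-methoxybenzaldehyde)
Product: 2 4-(TBSO)-3-methoxybenzaldehyde
Conditions: TBSCl, imidazole, DMF, 23 °C
Reagents that add atoms: tert-butyldimethylsilyl chloride, CC(C)(C)[Si](C)(C)Cl
Why: Imidazole-mediated silyl ether formation on the phenol is a standard protection that removes the acidic proton before the boron aldol and should leave the aldehyde untouched; no stereocenter is formed.

Step 2
Reactants: 3 (S)-4-benzyl-1,3-oxazolidin-2-one; 4 4-tert-butoxy-4-oxobutanoic acid (mono-tert-butyl succinate)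
Product: 6 tert-butyl 4-[(4S)-4-benzyl-2-oxo-1,3-oxazolidin-3-yl]-4-oxobutanoate, via mixed pivalic anhydride 5 (not isolated)
Conditions: t-BuCOCl, Et3N, THF, −20 °C; then 3, LiCl, −20 to 23 °C
Reagents that add atoms: none
Why: N-acylation of the oxazolidinone through a mixed anhydride (LiCl-assisted acyl transfer) should attach the auxiliary at the free carboxyl group only, since the pivaloyl carbonyl is too hindered to compete and the tert-butyl ester is inert; no new stereocenter.

Step 3
Reactants: 6 tert-butyl 4-[(4S)-4-benzyl-2-oxo-1,3-oxazolidin-3-yl]-4-oxobutanoate; 2 4-(TBSO)-3-methoxybenzaldehyde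
Product: 9 tert-butyl (3S)-4-[(4S)-4-benzyl-2-oxo-1,3-oxazolidin-3-yl]-3-[(S)-hydroxy(4-TBSO-3-methoxyphenyl)methyl]-4-oxobutanoate, via boron enolate 7 (not isolated), via boron aldolate 8 (not isolated)
Conditions: Bu2BOTf, i-Pr2NEt, CH2Cl2, −78 to 0 °C; then 2, −78 to 0 °C; then pH 7 buffer, MeOH, 30% H2O2, 0 °C
Reagents that add atoms: none
Why: Evans syn aldol reaction, in which the Z boron enolate of the imide (the ester is not enolised under soft enolisation) adds to the aldehyde through a closed chair transition state on the face opposite the benzyl group of the auxiliary, setting C8' and C7' together as the 2,3-syn (S,S) pair that the target requires.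

Step 4
Reactants: 9 the aldol adduct
Product: 10 tert-butyl (3S)-4-[(4S)-4-benzyl-2-oxo-1,3-oxazolidin-3-yl]-4-oxo-3-[(S)-(TBSO)(4-TBSO-3-methoxyphenyl)methyl]butanoate
Conditions: TBSOTf, 2,6-lutidine, CH2Cl2, −78 to 0 °C
Reagents that add atoms: tert-butyldimethylsilyl trifluoromethanesulfonate, CC(C)(C)[Si](C)(C)OS(=O)(=O)C(F)(F)F
Why: Silylation with a silyl triflate and a hindered base should protect the hindered benzylic carbinol without retro-aldol cleavage, which keeps O7' from lactonising later and from being ionised or oxidised in the key step; no stereocenter changes.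

Step 5
Reactants: 10 the silylated aldol imide
Product: 12 (4R)-4-[(S)-(TBSO)(4-TBSO-3-methoxyphenyl)methyl]oxolan-2-one, via hydroxy tert-butyl ester 11 (not isolated)
Conditions: LiBH4, H2O (1 equiv), Et2O, 0 °C; then camphorsulfonic acid (0.1 equiv), CH2Cl2, 23 °C
Reagents that add atoms: none
Why: Reductive cleavage of the N-acyl oxazolidinone by LiBH4 is selective for the activated imide carbonyl over the tert-butyl ester, and acid-catalysed intramolecular transesterification of the resulting γ-hydroxy ester should close the five-membered lactone through O9', the only free hydroxyl, without touching C7' or C8'.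

Step 6
Reactants: 13 [4-(benzyloxy)-3-methoxyphenyl]methanol
Product: 14 1-(benzyloxy)-4-(bromomethyl)-2-methoxybenzene
Conditions: PBr3, Et2O, 0 °C
Reagents that add atoms: phosphorus tribromide, BrP(Br)Br
Why: Conversion of a benzylic alcohol into the bromide with PBr3 (phosphite ester formation, then bromide displacement) is routine for electron-rich benzyl alcohols and provides the electrophile for the alkylation; no stereocenter.

Step 7
Reactants: 12 (4R)-4-[(S)-(TBSO)(4-TBSO-3-methoxyphenyl)methyl]oxolan-2-one; 14 1-(benzyloxy)-4-(bromomethyl)-2-methoxybenzene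
Product: 16 (3R,4R)-3-{[4-(benzyloxy)-3-methoxyphenyl]methyl}-4-[(S)-(TBSO)(4-TBSO-3-methoxyphenyl)methyl]oxolan-2-one, via lithium enolate 15 (not isolated)
Conditions: LiN(SiMe3)2, THF, −78 °C; then 14, DMPU, −78 to −40 °C
Reagents that add atoms: none
Why: Alkylation of a β-substituted γ-butyrolactone enolate, in which the benzylic bromide should approach the planar enolate anti to the bulky C4 substituent and so set C8 trans to C8' ((3R,4R)), the arrangement that becomes the 3,4-cis oxolane once O9' is bonded to C7 instead of C9.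

Step 8
Reactants: 16 the trans-benzylated lactone
Product: 17 (2R,3R)-2-{[4-(benzyloxy)-3-methoxyphenyl]methyl}-3-[(S)-(TBSO)(4-TBSO-3-methoxyphenyl)methyl]butane-1,4-diol
Conditions: LiBH4, THF, 0 to 23 °C
Reagents that add atoms: none
Why: Hydride reduction of the lactone to the 1,4-diol removes the temporary ring and frees O9' and O9 while silyl and benzyl ethers are inert to LiBH4, and C8 is no longer epimerisable afterwards.

Step 9
Reactants: 17 the benzyl-protected diol
Product: 18 (2R,3R)-2-[(4-hydroxy-3-methoxyphenyl)methyl]-3-[(S)-(TBSO)(4-TBSO-3-methoxyphenyl)methyl]butane-1,4-diol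
Conditions: H2 (1 atm), 10% Pd/C, EtOAc, 23 °C
Reagents that add atoms: none
Why: Hydrogenolysis of the aryl benzyl ether over Pd/C under neutral conditions should unmask only the ring A phenol, the switch for the key step, leaving the aryl and benzylic silyl ethers in place; no stereocenter is affected.

Step 10
Reactants: 18 the phenolic diol
Product: 20 {(2S,3R,4R)-4-[(S)-(TBSO)(4-TBSO-3-methoxyphenyl)methyl]-2-(4-hydroxy-3-methoxyphenyl)oxolan-3-yl}methanol, via p-quinone methide 19 (not isolated)
Conditions: DDQ (1.05 equiv), CH2Cl2/aqueous pH 7 phosphate buffer, 0 °C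
Reagents that add atoms: none
Why: DDQ removes a hydride equivalent from C7 of the free para-alkylphenol (electron transfer from the phenol, then loss of the benzylic proton) to give p-quinone methide 19, and the C9' hydroxyl adds to its exocyclic carbon C7 in an oxa-1,6-conjugate addition that restores the aromatic ring and forms the O–C7 bond; the closest known reaction type is the biomimetic DDQ-mediated quinone methide cyclisation of 4-hydroxybenzyl-substituted butane-1,4-diols to 2-aryloxolanes. The oxolane closes in the 5-exo-trig mode, the C7=C1 bond of the quinone methide lying outside the new ring. The new stereocenter C7 is controlled by the neighbouring stereocenter C8 (itself relayed from C8'): allylic 1,3-strain holds H8 in the plane of the quinone methide and the tethered oxygen attacks the face that leaves the aryl group trans to the C8 hydroxymethyl group, which is also the more stable arrangement because the aryl group then stands alone on its face of the ring. The step needs chemoselectivity between two electron-rich arenes and two benzylic positions, which is secured because only ring A carries a free phenol while ring B and O7' are silylated, so that C7'–H should not be attacked at 0 °C. It needs regioselectivity among the oxygens, which is secured because O9' closes a five-membered ring whereas O9 could only close an oxetane and O7' is blocked. Further oxidation of the phenolic product is limited by the near-stoichiometric charge of oxidant and the low temperature.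

Step 11
Reactants: 20 the bis-silylated oxolane
Product: 21 (S)-(4-hydroxy-3-methoxyphenyl)[(3R,4R,5S)-5-(4-hydroxy-3-methoxyphenyl)-4-(hydroxymethyl)oxolan-3-yl]methanol
Conditions: Bu4NF, AcOH, THF, 0 to 23 °C
Reagents that add atoms: none
Why: Fluoride-induced desilylation (driven by Si–F bond formation) should cleave the aryl and the benzylic silyl ether in one operation, and buffering with acetic acid avoids both the acid that would ionise the free benzylic positions (closure to the furofuran) and strongly basic phenoxide chemistry; no stereocenter is touched.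

**Compound list**

1 | vanillin (4-hydroxy-3-methoxybenzaldehyde) | COc1cc(C=O)ccc1O | starting material
2 | 4-(TBSO)-3-methoxybenzaldehyde | COc1cc(C=O)ccc1O[Si](C)(C)C(C)(C)C | intermediate
3 | (S)-4-benzyl-1,3-oxazolidin-2-one | O=C1N[C@@H](Cc2ccccc2)CO1 | starting material
4 | 4-tert-butoxy-4-oxobutanoic acid (mono-tert-butyl succinate) | CC(C)(C)OC(=O)CCC(=O)O | starting material
5 | mixed pivalic anhydride of 4 | CC(C)(C)OC(=O)CCC(=O)OC(=O)C(C)(C)C | intermediate
6 | tert-butyl 4-[(4S)-4-benzyl-2-oxo-1,3-oxazolidin-3-yl]-4-oxobutanoate | CC(C)(C)OC(=O)CCC(=O)N1[C@@H](Cc2ccccc2)COC1=O | intermediate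
7 | (Z)-dibutylboron enolate of 6 | CCCCB(CCCC)O/C(N1[C@@H](Cc2ccccc2)COC1=O)=C\CC(=O)OC(C)(C)C | intermediate
8 | dibutylboron aldolate of 9 | COc1cc([C@@H](OB(CCCC)CCCC)[C@H](CC(=O)OC(C)(C)C)C(=O)N2[C@@H](Cc3ccccc3)COC2=O)ccc1O[Si](C)(C)C(C)(C)C | intermediate
9 | tert-butyl (3S)-4-[(4S)-4-benzyl-2-oxo-1,3-oxazolidin-3-yl]-3-[(S)-hydroxy(4-TBSO-3-methoxyphenyl)methyl]-4-oxobutanoate | COc1cc([C@@H](O)[C@H](CC(=O)OC(C)(C)C)C(=O)N2[C@@H](Cc3ccccc3)COC2=O)ccc1O[Si](C)(C)C(C)(C)C | intermediate
10 | tert-butyl (3S)-4-[(4S)-4-benzyl-2-oxo-1,3-oxazolidin-3-yl]-4-oxo-3-[(S)-(TBSO)(4-TBSO-3-methoxyphenyl)methyl]butanoate | COc1cc([C@@H](O[Si](C)(C)C(C)(C)C)[C@H](CC(=O)OC(C)(C)C)C(=O)N2[C@@H](Cc3ccccc3)COC2=O)ccc1O[Si](C)(C)C(C)(C)C | intermediate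
11 | tert-butyl (3R)-4-hydroxy-3-[(S)-(TBSO)(4-TBSO-3-methoxyphenyl)methyl]butanoate | COc1cc([C@@H](O[Si](C)(C)C(C)(C)C)[C@H](CC(=O)OC(C)(C)C)CO)ccc1O[Si](C)(C)C(C)(C)C | intermediate
12 | (4R)-4-[(S)-(TBSO)(4-TBSO-3-methoxyphenyl)methyl]oxolan-2-one | COc1cc([C@@H](O[Si](C)(C)C(C)(C)C)[C@H]2COC(=O)C2)ccc1O[Si](C)(C)C(C)(C)C | intermediate
13 | [4-(benzyloxy)-3-methoxyphenyl]methanol | COc1cc(CO)ccc1OCc2ccccc2 | starting material
14 | 1-(benzyloxy)-4-(bromomethyl)-2-methoxybenzene | COc1cc(CBr)ccc1OCc2ccccc2 | intermediate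
15 | lithium enolate of 12 | COc1cc([C@@H](O[Si](C)(C)C(C)(C)C)[C@H]2COC(O[Li])=C2)ccc1O[Si](C)(C)C(C)(C)C | intermediate
16 | (3R,4R)-3-{[4-(benzyloxy)-3-methoxyphenyl]methyl}-4-[(S)-(TBSO)(4-TBSO-3-methoxyphenyl)methyl]oxolan-2-one | COc1cc([C@@H](O[Si](C)(C)C(C)(C)C)[C@H]2COC(=O)[C@@H]2Cc3ccc(OCc4ccccc4)c(OC)c3)ccc1O[Si](C)(C)C(C)(C)C | intermediate
17 | (2R,3R)-2-{[4-(benzyloxy)-3-methoxyphenyl]methyl}-3-[(S)-(TBSO)(4-TBSO-3-methoxyphenyl)methyl]butane-1,4-diol | COc1cc([C@@H](O[Si](C)(C)C(C)(C)C)[C@@H](CO)[C@H](CO)Cc2ccc(OCc3ccccc3)c(OC)c2)ccc1O[Si](C)(C)C(C)(C)C | intermediate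
18 | (2R,3R)-2-[(4-hydroxy-3-methoxyphenyl)methyl]-3-[(S)-(TBSO)(4-TBSO-3-methoxyphenyl)methyl]butane-1,4-diol | COc1cc([C@@H](O[Si](C)(C)C(C)(C)C)[C@@H](CO)[C@H](CO)Cc2ccc(O)c(OC)c2)ccc1O[Si](C)(C)C(C)(C)C | intermediate
19 | p-quinone methide of 18 (4-alkylidene-2-methoxycyclohexa-2,5-dien-1-one with exocyclic C7=C1 bond; C8, C8', C7' as in 18) | COc1cc([C@@H](O[Si](C)(C)C(C)(C)C)[C@@H](CO)[C@H](CO)C=C2C=CC(=O)C(OC)=C2)ccc1O[Si](C)(C)C(C)(C)C | intermediate
20 | {(2S,3R,4R)-4-[(S)-(TBSO)(4-TBSO-3-methoxyphenyl)methyl]-2-(4-hydroxy-3-methoxyphenyl)oxolan-3-yl}methanol | COc1cc([C@@H](O[Si](C)(C)C(C)(C)C)[C@H]2CO[C@H](c3ccc(O)c(OC)c3)[C@H]2CO)ccc1O[Si](C)(C)C(C)(C)C | intermediate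
21 | (S)-(4-hydroxy-3-methoxyphenyl)[(3R,4R,5S)-5-(4-hydroxy-3-methoxyphenyl)-4-(hydroxymethyl)oxolan-3-yl]methanol | COc1cc([C@@H](O)[C@H]2CO[C@H](c3ccc(O)c(OC)c3)[C@H]2CO)ccc1O | target

**Step count and risks**

Total step count: 11. Longest linear sequence: 9 steps (steps 2, 3, 4, 5, 7, 8, 9, 10, 11; the sequence from vanillin through step 1 is equally long).

Steps most likely to fail:

1. Step 10. What may go wrong: a second oxidation of the phenolic product at C7 (now a benzylic ether position), capture of the quinone methide by water or by the electron-rich ring B (Friedel–Crafts closure to an aryltetralin), or tautomerisation of the quinone methide to the styrene. The fallback is non-oxidative: the leaving group at C7 is installed by an aldol reaction instead of C–H oxidation. It sets out from 12. The lithium enolate 15 is added to commercial 4-formyl-2-methoxyphenyl acetate at −78 °C to give the trans aldol adduct (3S,4R)-3-[(4-acetoxy-3-methoxyphenyl)(hydroxy)methyl]-4-[(S)-(TBSO)(4-TBSO-3-methoxyphenyl)methyl]oxolan-2-one F1; either carbinol epimer is usable, because C7 becomes planar later. LiBH4 in THF then reduces the lactone and cleaves the aryl acetate in the same operation to the phenolic triol (2R,3R)-2-[hydroxy(4-hydroxy-3-methoxyphenyl)methyl]-3-[(S)-(TBSO)(4-TBSO-3-methoxyphenyl)methyl]butane-1,4-diol F2. Pyridinium p-toluenesulfonate in CH2Cl2 at 0 °C should ionise only the p-hydroxybenzylic alcohol, through the same quinone methide 19, and the route is rejoined at 20.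

2. Step 5. What may go wrong: migration of the silyl group from O7' to O9' at the alkoxide stage followed by closure of the isomeric lactone through O7', acid-induced ionisation of the benzylic silyl ether during lactonisation, or partial reduction of the ester. The fallback replaces transesterification by oxidative lactonisation. It sets out from 10. Excess LiBH4 with MeOH in THF reduces imide and ester to the diol (2R)-2-[(S)-(TBSO)(4-TBSO-3-methoxyphenyl)methyl]butane-1,4-diol F3. TEMPO (catalytic) with PhI(OAc)2 in CH2Cl2 should then oxidise the less hindered primary alcohol (C9) to the lactol and on to the lactone, coming back to the route at 12.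

3. Step 7. What may go wrong: slow alkylation of the hindered enolate, which allows proton exchange with the product, dialkylation or loss of trans selectivity, and consumption of the bromide by side reactions. The fallback replaces alkylation by aldol addition and reductive removal of the benzylic oxygen. It sets out from 12. The enolate 15 is added to commercial 4-(benzyloxy)-3-methoxybenzaldehyde, an electrophile that reacts fast at −78 °C and also enters trans, to give (3S,4R)-3-{[4-(benzyloxy)-3-methoxyphenyl](hydroxy)methyl}-4-[(S)-(TBSO)(4-TBSO-3-methoxyphenyl)methyl]oxolan-2-one F4. Hydrogenolysis (H2, Pd/C, EtOAc–AcOH) should remove the benzyl ether and then the p-hydroxybenzylic hydroxyl to give (3R,4R)-3-[(4-hydroxy-3-methoxyphenyl)methyl]-4-[(S)-(TBSO)(4-TBSO-3-methoxyphenyl)methyl]oxolan-2-one F5. LiBH4 reduction of F5 rejoins the route at 18.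

Further compounds
F1 | step 10 | (3S,4R)-3-[(4-acetoxy-3-methoxyphenyl)(hydroxy)methyl]-4-[(S)-(TBSO)(4-TBSO-3-methoxyphenyl)methyl]oxolan-2-one (carbinol epimers) | COc1cc([C@@H](O[Si](C)(C)C(C)(C)C)[C@H]2COC(=O)[C@@H]2C(O)c3ccc(OC(C)=O)c(OC)c3)ccc1O[Si](C)(C)C(C)(C)C
F2 | step 10 | (2R,3R)-2-[hydroxy(4-hydroxy-3-methoxyphenyl)methyl]-3-[(S)-(TBSO)(4-TBSO-3-methoxyphenyl)methyl]butane-1,4-diol (carbinol epimers) | COc1cc([C@@H](O[Si](C)(C)C(C)(C)C)[C@@H](CO)[C@H](CO)C(O)c2ccc(O)c(OC)c2)ccc1O[Si](C)(C)C(C)(C)C
F3 | step 5 | (2R)-2-[(S)-(TBSO)(4-TBSO-3-methoxyphenyl)methyl]butane-1,4-diol | COc1cc([C@@H](O[Si](C)(C)C(C)(C)C)[C@H](CCO)CO)ccc1O[Si](C)(C)C(C)(C)C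
F4 | step 7 | (3S,4R)-3-{[4-(benzyloxy)-3-methoxyphenyl](hydroxy)methyl}-4-[(S)-(TBSO)(4-TBSO-3-methoxyphenyl)methyl]oxolan-2-one (carbinol epimers) | COc1cc([C@@H](O[Si](C)(C)C(C)(C)C)[C@H]2COC(=O)[C@@H]2C(O)c3ccc(OCc4ccccc4)c(OC)c3)ccc1O[Si](C)(C)C(C)(C)C
F5 | step 7 | (3R,4R)-3-[(4-hydroxy-3-methoxyphenyl)methyl]-4-[(S)-(TBSO)(4-TBSO-3-methoxyphenyl)methyl]oxolan-2-one | COc1cc([C@@H](O[Si](C)(C)C(C)(C)C)[C@H]2COC(=O)[C@@H]2Cc3ccc(O)c(OC)c3)ccc1O[Si](C)(C)C(C)(C)C
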